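Retrosynthesis: the O7–S bond is cut first. Ring B is then taken apart by a retro-[4+2] across C1'–C2' and C5'–C6', and ring C is opened at O1–C2 and C2–C3 back to a phloroacetophenone.
Enabling feature: ring B (C1'–C6') is a catechol attached to C2. Its C2'–C3'(O)–C4'(O)–C5' half maps onto a 2,3-dioxygenated butadiene, and its C1'–C6' edge maps onto an ethynyl group at C2 that is polarised through C2=C3 by the C4 carbonyl.
Forward: ring A is purchased and ring C is closed by Claisen condensation and cyclodehydration. The C2 formyl group is homologated to the alkyne, and ring B is built by cycloaddition and then dehydrogenated.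
Endgame: the benzyl ethers on ring A and the silyl ethers on ring B are removed independently, so O5 and O7 are freed alone. The chelated 5-OH stays inert, only O7 is sulfated, and fluoride then releases the catechol.
Stereochemistry: the target is achiral, and no stereocentre is made or needed at any stage of the main route.
Key step: step 6

Assumption: the target is taken as the free hydrogen sulfate, as drawn. Aryl hydrogen sulfates keep best as salts, so the material is carried as its pyridinium salt and protonated only in the last operation.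

Step 1
Reactants: 1 2',4',6'-trihydroxyacetophenone
Product: 2 1-[2,4-bis(benzyloxy)-6-hydroxyphenyl]ethan-1-one
Conditions: BnBr (2.1 equiv), K2CO3 (2.2 equiv), DMF, rt to 50 °C
Reagents that add atoms: benzyl bromide, BrCc1ccccc1
Why: Williamson etherification alkylates the 4-OH and one of the two equivalent ortho OH groups, after which the last OH is hydrogen-bonded to the acetyl carbonyl and is too poor a nucleophile for the limiting bromide.

Step 2
Reactants: 2 1-[2,4-bis(benzyloxy)-6-hydroxyphenyl]ethan-1-one; 3 ethyl diethoxyacetate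
Product: 4 1-[2,4-bis(benzyloxy)-6-hydroxyphenyl]-4,4-diethoxybutane-1,3-dione
Conditions: NaH (4 equiv), 3 (1.5 equiv), THF, reflux; sat. aq. NH4Cl, 0 °C
Reagents that add atoms: none
Why: In this crossed Claisen condensation the phenoxide/enolate dianion of 2 is acylated at its methyl carbon by ester 3, which does not self-condense, and deprotonation of the β-diketone drives the equilibrium and sets the future C2–C3 bond.

Step 3
Reactants: 4 1-[2,4-bis(benzyloxy)-6-hydroxyphenyl]-4,4-diethoxybutane-1,3-dione
Product: 6 5,7-bis(benzyloxy)-4-oxo-4H-chromene-2-carbaldehyde, via 2-(diethoxymethyl)chromone 5 (not isolated)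
Conditions: 3 M aq. HCl–THF (1:3), reflux; toluene azeotrope to dry
Reagents that add atoms: water, O
Why: Acid-catalysed cyclodehydration of an o-hydroxyaryl β-diketone (the classical chromone closure, 6-exo-trig attack of the only free phenol followed by loss of water) forms O1–C2, and the same dilute acid hydrolyses the acetal while being too mild to cleave aryl benzyl ethers.

Step 4
Reactants: 6 5,7-bis(benzyloxy)-4-oxo-4H-chromene-2-carbaldehyde
Product: 7 5,7-bis(benzyloxy)-2-ethynyl-4H-chromen-4-one
Conditions: Me3SiCHN2 (1.3 equiv), LiN(iPr)2 (LDA, 1.2 equiv), THF, –78 °C; then 6, –78 °C to rt; sat. aq. NH4Cl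
Reagents that add atoms: (trimethylsilyl)diazomethane, C[Si](C)(C)C=[N+]=[N-]
Why: In the Colvin rearrangement (the aprotic relative of the Seyferth–Gilbert homologation), 1,2-addition to the aldehyde, Peterson-type loss of silanolate, loss of N2 and a 1,2-hydrogen shift should give the terminal alkyne, and the absence of alcohol and alkoxide avoids conjugate addition to the pyrone or to the activated triple bond.

Step 5
Reactants: 8 biacetyl (butane-2,3-dione)
Product: 9 2,3-bis(tert-butyldimethylsilyloxy)buta-1,3-diene
Conditions: TBSOTf (2.2 equiv), Et3N (3 equiv), CH2Cl2, 0 °C to rt; bulb-to-bulb distillation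
Reagents that add atoms: tert-butyldimethylsilyl triflate, CC(C)(C)[Si](C)(C)OS(=O)(=O)C(F)(F)F
Why: Double soft enolisation and O-silylation of a 1,2-diketone with a silyl triflate and a tertiary amine is the standard access to 2,3-bis(silyloxy)butadienes, and TBS is chosen so that the ethers outlast heating, DDQ, hydrogenolysis and sulfation.

Step 6
Reactants: 7 5,7-bis(benzyloxy)-2-ethynyl-4H-chromen-4-one; 9 2,3-bis(tert-butyldimethylsilyloxy)buta-1,3-diene
Product: 10 5,7-bis(benzyloxy)-2-[4,5-bis(tert-butyldimethylsilyloxy)cyclohexa-1,4-dien-1-yl]-4H-chromen-4-one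
Conditions: 9 (4 equiv), BHT (cat.), toluene, base-washed sealed tube, 150 °C; filtration through Et3N-deactivated SiO2
Reagents that add atoms: none
Why: This is a normal-electron-demand Diels–Alder reaction in which s-cis diene 9, its HOMO raised by two silyloxy donors, adds suprafacially and in one concerted event to the terminal alkyne of 7, whose LUMO is lowered by conjugation through C2=C3 to the C4 carbonyl (a vinylogous ynone). The closest known reaction types are the thermal cycloadditions of 2,3-bis(silyloxy)butadienes to ynones, propiolates and acetylenedicarboxylates, and the Diels–Alder reactions of 2-styrylchromones, in which the exocyclic π bond and not the pyrone acts as dienophile. Ring B is closed as a six-membered carbocycle by intermolecular [4+2] annulation, C1'–C2' and C5'–C6' forming together and leaving the C3'=C4' bis(silyl enol ether) and the C1'=C6' alkene as a skipped diene. No stereocentre is created, and because both ends of 9 are identical only one constitutional isomer can arise. The step needs site selectivity for the triple bond over the pyrone C2=C3 bond, and this is secured by the unhindered CH terminus, by the fact that the alkyne reacts without interrupting the pyrone conjugation, and by the trisubstituted, O1-donated (vinylogous ester) nature of C2=C3. Acid-free glass and the absence of Lewis acids keep the silyl enol ethers out of a stepwise Mukaiyama–Michael addition at C2.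

Step 7
Reactants: 10 5,7-bis(benzyloxy)-2-[4,5-bis(tert-butyldimethylsilyloxy)cyclohexa-1,4-dien-1-yl]-4H-chromen-4-one
Product: 11 5,7-bis(benzyloxy)-2-[3,4-bis(tert-butyldimethylsilyloxy)phenyl]-4H-chromen-4-one
Conditions: DDQ (1.05 equiv), toluene, 0 °C to rt
Reagents that add atoms: none
Why: In this DDQ dehydrogenation of a 1,4-cyclohexadiene, hydride abstraction from a doubly allylic CH2 gives a silyloxy-stabilised cation that loses the proton across the ring, with aromatisation as the driving force, while unactivated benzyl ethers are inert to DDQ at this temperature.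

Step 8
Reactants: 11 5,7-bis(benzyloxy)-2-[3,4-bis(tert-butyldimethylsilyloxy)phenyl]-4H-chromen-4-one
Product: 12 2-[3,4-bis(tert-butyldimethylsilyloxy)phenyl]-5,7-dihydroxy-4H-chromen-4-one
Conditions: H2 (1 atm), 10% Pd/C, EtOAc–THF, rt
Reagents that add atoms: none
Why: Catalytic hydrogenolysis removes the aryl benzyl ethers, and in an aprotic solvent the aryl silyl ethers persist and the flavone C2=C3 bond, being part of the conjugated pyrone, should not be reduced at atmospheric pressure.

Step 9
Reactants: 12 2-[3,4-bis(tert-butyldimethylsilyloxy)phenyl]-5,7-dihydroxy-4H-chromen-4-one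
Product: 13 pyridinium 2-[3,4-bis(tert-butyldimethylsilyloxy)phenyl]-5-hydroxy-4-oxo-4H-chromen-7-yl sulfate
Conditions: SO3·pyridine (1.5 equiv), pyridine, 0 °C to rt; Sephadex LH-20
Reagents that add atoms: sulfur trioxide–pyridine complex, O=S(=O)([O-])[n+]1ccccc1
Why: In this O-sulfation of a phenol with an amine–SO3 complex the 7-OH is the most acidic and the only accessible phenol (a vinylogous acid of the C4 carbonyl), whereas the 5-OH is held in a six-membered hydrogen bond to C4=O and ring B is silylated.

Step 10
Reactants: 13 pyridinium 2-[3,4-bis(tert-butyldimethylsilyloxy)phenyl]-5-hydroxy-4-oxo-4H-chromen-7-yl sulfate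
Product: 15 luteolin 7-sulfate (2-(3,4-dihydroxyphenyl)-5-hydroxy-4-oxo-4H-chromen-7-yl hydrogen sulfate), via pyridinium luteolin 7-sulfate 14 (not isolated)
Conditions: HF·pyridine, pyridine–THF, 0 °C to rt (plastic vessel); then sulfonic acid cation-exchange resin (H+ form), MeOH–H2O, 0 °C; lyophilisation
Reagents that add atoms: none
Why: Fluoride-driven cleavage of the aryl silyl ethers (Si–F bond strength) takes place in a pyridine-buffered medium that is not acidic enough to solvolyse the aryl sulfate, and cold cation exchange then replaces pyridinium by a proton.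

Compound list
1 | 2',4',6'-trihydroxyacetophenone | CC(=O)c1c(O)cc(O)cc1O | starting material
2 | 1-[2,4-bis(benzyloxy)-6-hydroxyphenyl]ethan-1-one | CC(=O)c1c(O)cc(OCc2ccccc2)cc1OCc1ccccc1 | intermediate
3 | ethyl diethoxyacetate | CCOC(OCC)C(=O)OCC | starting material
4 | 1-[2,4-bis(benzyloxy)-6-hydroxyphenyl]-4,4-diethoxybutane-1,3-dione | CCOC(OCC)C(=O)CC(=O)c1c(O)cc(OCc2ccccc2)cc1OCc1ccccc1 | intermediate
5 | 5,7-bis(benzyloxy)-2-(diethoxymethyl)-4H-chromen-4-one (not isolated) | CCOC(OCC)c1cc(=O)c2c(OCc3ccccc3)cc(OCc3ccccc3)cc2o1 | intermediate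
6 | 5,7-bis(benzyloxy)-4-oxo-4H-chromene-2-carbaldehyde | O=Cc1cc(=O)c2c(OCc3ccccc3)cc(OCc3ccccc3)cc2o1 | intermediate
7 | 5,7-bis(benzyloxy)-2-ethynyl-4H-chromen-4-one | C#Cc1cc(=O)c2c(OCc3ccccc3)cc(OCc3ccccc3)cc2o1 | intermediate
8 | biacetyl (butane-2,3-dione) | CC(=O)C(C)=O | starting material
9 | 2,3-bis(tert-butyldimethylsilyloxy)buta-1,3-diene | C=C(O[Si](C)(C)C(C)(C)C)C(=C)O[Si](C)(C)C(C)(C)C | intermediate
10 | 5,7-bis(benzyloxy)-2-[4,5-bis(tert-butyldimethylsilyloxy)cyclohexa-1,4-dien-1-yl]-4H-chromen-4-one | CC(C)(C)[Si](C)(C)OC1=C(O[Si](C)(C)C(C)(C)C)CC(c2cc(=O)c3c(OCc4ccccc4)cc(OCc4ccccc4)cc3o2)=CC1 | intermediate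
11 | 5,7-bis(benzyloxy)-2-[3,4-bis(tert-butyldimethylsilyloxy)phenyl]-4H-chromen-4-one | CC(C)(C)[Si](C)(C)Oc1ccc(-c2cc(=O)c3c(OCc4ccccc4)cc(OCc4ccccc4)cc3o2)cc1O[Si](C)(C)C(C)(C)C | intermediate
12 | 2-[3,4-bis(tert-butyldimethylsilyloxy)phenyl]-5,7-dihydroxy-4H-chromen-4-one | CC(C)(C)[Si](C)(C)Oc1ccc(-c2cc(=O)c3c(O)cc(O)cc3o2)cc1O[Si](C)(C)C(C)(C)C | intermediate
13 | pyridinium 2-[3,4-bis(tert-butyldimethylsilyloxy)phenyl]-5-hydroxy-4-oxo-4H-chromen-7-yl sulfate | CC(C)(C)[Si](C)(C)Oc1ccc(-c2cc(=O)c3c(O)cc(OS(=O)(=O)[O-])cc3o2)cc1O[Si](C)(C)C(C)(C)C.c1cc[nH+]cc1 | intermediate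
14 | pyridinium luteolin 7-sulfate (not isolated) | O=c1cc(-c2ccc(O)c(O)c2)oc2cc(OS(=O)(=O)[O-])cc(O)c12.c1cc[nH+]cc1 | intermediate
15 | luteolin 7-sulfate | O=c1cc(-c2ccc(O)c(O)c2)oc2cc(OS(=O)(=O)O)cc(O)c12 | target

Total step count: 10 (nine in the main line and one for the diene). Longest linear sequence: 9 steps (1 to 15 through steps 1–4 and 6–10).

Steps most likely to fail

1. Step 6.
- Risk: the alkyne is activated only by vinylogy and ring A is electron-rich. The cycloaddition may therefore be so slow that thermal oligomerisation of 7 and decomposition or silyl transfer of 9 overtake it.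
- Fallback: a nitroalkene replaces the triple bond as its synthetic equivalent, and the same two ring B bonds are formed.
- From aldehyde 6, Henry condensation with nitromethane (NH4OAc, AcOH, 90 °C) should give 5,7-bis(benzyloxy)-2-[(E)-2-nitroethenyl]-4H-chromen-4-one F1, a much stronger dienophile.
- Cycloaddition of F1 with 9 (toluene, 80–110 °C) should give (±)-trans-5,7-bis(benzyloxy)-2-[3,4-bis(tert-butyldimethylsilyloxy)-6-nitrocyclohex-3-en-1-yl]-4H-chromen-4-one F2, whose trans relationship follows from the E alkene.
- DBU (CH2Cl2, 0 °C to rt) should then remove the acidic hydrogen at the chromone-bearing carbon and expel nitrite (E1cB). This comes back to the route at 10.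

2. Step 4.
- Risk: the lithiated reagent or the liberated silanolate may add to C2 of the pyrone and open the ring, or base may oligomerise the activated terminal alkyne.
- Fallback: the carbene rearrangement is replaced by olefination and elimination under weak bases.
- From 6, Corey–Fuchs-type dibromoolefination (CBr4, PPh3, CH2Cl2, 0 °C) should give 5,7-bis(benzyloxy)-2-(2,2-dibromoethenyl)-4H-chromen-4-one F3.
- Hydrogenolysis with Bu3SnH catalysed by Pd(PPh3)4 (toluene, rt) should remove the less hindered bromide, the one trans to the chromone. This should give 5,7-bis(benzyloxy)-2-[(Z)-2-bromoethenyl]-4H-chromen-4-one F4.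
- Anti elimination of HBr from F4 with DBU (MeCN, rt to 50 °C) comes back to the route at 7.

3. Step 9.
- Risk: discrimination between O7 and O5 may be incomplete, leading to over-sulfation. The amphiphilic salt, or its silyl ethers, may also be lost during purification.
- Fallback: the sulfate is introduced as a neutral diester that can be chromatographed on silica.
- From 12, 2,2,2-trichloroethyl chlorosulfate (1 equiv, Et3N, DMAP, THF, 0 °C) should give 2-[3,4-bis(tert-butyldimethylsilyloxy)phenyl]-5-hydroxy-4-oxo-4H-chromen-7-yl 2,2,2-trichloroethyl sulfate F5, which chromatography frees from any O5 isomer.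
- HF·pyridine (THF, 0 °C to rt) should then give 2-(3,4-dihydroxyphenyl)-5-hydroxy-4-oxo-4H-chromen-7-yl 2,2,2-trichloroethyl sulfate F6.
- Reductive fragmentation of the trichloroethyl group (Zn, HCO2NH4, MeOH, rt) should give ammonium luteolin 7-sulfate F7.
- Cold cation exchange (H+ form resin) comes back to the route at 15.

Further compounds
F1 | step 6 | 5,7-bis(benzyloxy)-2-[(E)-2-nitroethenyl]-4H-chromen-4-one | O=[N+]([O-])/C=C/c1cc(=O)c2c(OCc3ccccc3)cc(OCc3ccccc3)cc2o1
F2 | step 6 | (±)-trans-5,7-bis(benzyloxy)-2-[3,4-bis(tert-butyldimethylsilyloxy)-6-nitrocyclohex-3-en-1-yl]-4H-chromen-4-one (racemic, one enantiomer drawn) | O=[N+]([O-])[C@@H]1CC(O[Si](C)(C)C(C)(C)C)=C(O[Si](C)(C)C(C)(C)C)C[C@H]1c1cc(=O)c2c(OCc3ccccc3)cc(OCc3ccccc3)cc2o1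
F3 | step 4 | 5,7-bis(benzyloxy)-2-(2,2-dibromoethenyl)-4H-chromen-4-one | BrC(Br)=Cc1cc(=O)c2c(OCc3ccccc3)cc(OCc3ccccc3)cc2o1
F4 | step 4 | 5,7-bis(benzyloxy)-2-[(Z)-2-bromoethenyl]-4H-chromen-4-one | Br/C=C\c1cc(=O)c2c(OCc3ccccc3)cc(OCc3ccccc3)cc2o1
F5 | step 9 | 2-[3,4-bis(tert-butyldimethylsilyloxy)phenyl]-5-hydroxy-4-oxo-4H-chromen-7-yl 2,2,2-trichloroethyl sulfate | CC(C)(C)[Si](C)(C)Oc1ccc(-c2cc(=O)c3c(O)cc(OS(=O)(=O)OCC(Cl)(Cl)Cl)cc3o2)cc1O[Si](C)(C)C(C)(C)C
F6 | step 9 | 2-(3,4-dihydroxyphenyl)-5-hydroxy-4-oxo-4H-chromen-7-yl 2,2,2-trichloroethyl sulfate | O=c1cc(-c2ccc(O)c(O)c2)oc2cc(OS(=O)(=O)OCC(Cl)(Cl)Cl)cc(O)c12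
F7 | step 9 | ammonium luteolin 7-sulfate | O=c1cc(-c2ccc(O)c(O)c2)oc2cc(OS(=O)(=O)[O-])cc(O)c12.[NH4+]
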